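The route rests on opening the cyclohexene at its tetrasubstituted C5=C10 alkene (britannilactone numbering), the one ring bond that carries no stereocentre. Ring-closing metathesis of the C5 and C10 methylidenes of an acyclic diene closes this six-membered ring onto the existing C7–C8 γ-lactone, whose cis C6 and C9 arms hold the two olefins close, and gives the target itself; the electron-poor C11=C13 exo-methylene is a spectator. The precursor is the seco-diene diacetate with all four stereocentres in place: C4 from (S)-citronellal, C6 from a catalytic asymmetric alkynylation, C7 and C8 from a chair allylboration–lactonisation of an (E)-2-(borylmethyl)enoate with 3-methylbut-3-enal.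

Key step: step 11

Remarks and assumptions
- Numbering: britannilactone numbering locates atoms throughout. C1 is CH2OAc, C4 is the CH(CH3) centre, C5=C10 is the ring alkene, C6 is CHOAc, C7/C8 is the lactone fusion, C11=C13 is the exo-methylene and C12 is the lactone carbonyl. In the systematic names of the acyclic ester intermediates, C4 is britannilactone C6 and C6 is britannilactone C4.
- Assumption: in step 2 the ProPhenol antipode is the one that delivers the alkynyl group to the Re face of the aldehyde carbon. The sense should be confirmed by Mosher ester analysis on the first run; both antipodes are commercial.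
- Design point: the cis C7–C8 lactone requires the allylboronate in which C6 is cis to the CH2B group, that is the (E)-enoate. Syn hydride addition to the ynoate with direct boronate trapping would give the other geometry and hence the trans-lactone. The alkene is therefore built by hydroxyl-directed trans-hydroalumination/iodination and a stereoretentive cross-coupling.
- CIP note: the descriptor at britannilactone C6 is S while the alkyne is present and R afterwards. The descriptor at C7 is S in the free diol and R in the silyl ether, the diacetate and the target. The spatial arrangement does not change in either case. The diene diacetate and the target have the same configuration, (4S,6R,7R,8R).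

Step 1
Reactants: 1 (S)-citronellal
Product: 2 (3S)-3,7-dimethyl-2-methylideneoct-6-enal
Conditions: 37% aq. HCHO, pyrrolidine (10 mol%), EtCO2H (10 mol%), i-PrOH, 45 °C
Reagents that add atoms: formaldehyde, C=O
Why: Amine-catalysed α-methylenation (Mannich condensation of the pyrrolidine enamine with formaldehyde, then β-elimination) installs the C5 methylidene, and C4 is preserved because it is not enolisable in the aldehyde or in the product enal.

Step 2
Reactants: 2 (3S)-3,7-dimethyl-2-methylideneoct-6-enal; 3 methyl propiolate
Product: 5 methyl (4S,6S)-4-hydroxy-6,10-dimethyl-5-methylideneundec-9-en-2-ynoate, via methylzinc alkynylide 4 (not isolated)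
Conditions: Me2Zn (3 equiv), ProPhenol (20 mol%, antipode for Re-face addition), Ph3P=O (40 mol%), PhMe, 0–4 °C; aq. NH4Cl
Reagents that add atoms: none
Why: ProPhenol–dinuclear zinc asymmetric alkynylation of an aldehyde, in which the zinc alkynylide adds 1,2 to the non-enolisable enal under catalyst control from the Re face and so sets the C6 carbinol (4S in the ynoate) largely independently of the remote C4 centre.

Step 3
Reactants: 5 methyl (4S,6S)-4-hydroxy-6,10-dimethyl-5-methylideneundec-9-en-2-ynoate
Product: 7 methyl (4S,6S)-4-hydroxy-6-methyl-5-methylidene-9-oxonon-2-ynoate, via ozonide 6 (not isolated)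
Conditions: O3/O2, CH2Cl2, −78 °C, Sudan Red 7B end point; then Me2S, −78 °C→rt
Reagents that add atoms: ozone, [O-][O+]=O
Why: Chemoselective ozonolysis (Criegee mechanism) with reductive work-up, in which electrophilic ozone cleaves the electron-rich trisubstituted alkene far faster than the alkynoate or the C5 methylidene (deactivated by the adjacent carbinol and alkynyl ester), the dye end point prevents over-oxidation, and dimethyl sulfide reduces the ozonide without adding to the ynoate.

Step 4
Reactants: 7 methyl (4S,6S)-4-hydroxy-6-methyl-5-methylidene-9-oxonon-2-ynoate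
Product: 9 methyl (2Z,4R,6S)-4,9-dihydroxy-2-iodo-6-methyl-5-methylidenenon-2-enoate, via alkenylaluminate 8 (not isolated)
Conditions: Red-Al (2.5 equiv), THF, −72 °C; then I2, THF, −72→−20 °C; aq. Rochelle salt
Reagents that add atoms: iodine, II
Why: Hydroxyl-directed trans-hydroalumination of a γ-hydroxy ynoate followed by iodinolysis, in which hydride goes to C7 and aluminium to C11 (held cis to C6 in the five-membered chelate) so that iodine replaces aluminium with retention to give the (Z)-α-iodo enoate, while the same reagent reduces the C1 aldehyde and the methyl ester should survive at −72 °C; no stereocentre is formed.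

Step 5
Reactants: 9 methyl (2Z,4R,6S)-4,9-dihydroxy-2-iodo-6-methyl-5-methylidenenon-2-enoate
Product: 10 methyl (2Z,4R,6S)-4,9-bis(tert-butyldimethylsilyloxy)-2-iodo-6-methyl-5-methylidenenon-2-enoate
Conditions: TBSOTf (2.6 equiv), 2,6-lutidine, CH2Cl2, −78→0 °C
Reagents that add atoms: tert-butyldimethylsilyl triflate, CC(C)(C)[Si](C)(C)OS(=O)(=O)C(F)(F)F
Why: Silyl triflate silylation under a hindered base protects the secondary allylic C6 hydroxyl and the primary C1 hydroxyl in one operation without touching the iodo enoate.

Step 6
Reactants: 10 methyl (2Z,4R,6S)-4,9-bis(tert-butyldimethylsilyloxy)-2-iodo-6-methyl-5-methylidenenon-2-enoate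
Product: 11 methyl (2E,4R,6S)-4,9-bis(tert-butyldimethylsilyloxy)-6-methyl-5-methylidene-2-[(4,4,5,5-tetramethyl-1,3,2-dioxaborolan-2-yl)methyl]non-2-enoate
Conditions: ICH2Bpin, Zn dust (TMSCl-activated), THF, rt; then 10, Pd(PPh3)4 (5 mol%), THF, 40 °C
Reagents that add atoms: 2-(iodomethyl)-4,4,5,5-tetramethyl-1,3,2-dioxaborolane, ICB1OC(C)(C)C(C)(C)O1
Why: Negishi cross-coupling of the alkenyl iodide with the α-boryl alkylzinc reagent formed by zinc insertion proceeds with retention of alkene geometry and so places the CH2B group cis to C6, which is the (E)-2-alkoxycarbonyl allylboronate needed for the cis-lactone.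

Step 7
Reactants: 12 3-methylbut-3-en-1-ol
Product: 13 3-methylbut-3-enal
Conditions: Dess–Martin periodinane, pyridine, CH2Cl2, 0 °C→rt; filtered through a short silica plug and used at once as a solution
Reagents that add atoms: none
Why: Dess–Martin oxidation under pyridine buffering gives the β,γ-unsaturated aldehyde without migration of the double bond into conjugation, and the aldehyde is used at once as a solution.

Step 8
Reactants: 11 methyl (2E,4R,6S)-4,9-bis(tert-butyldimethylsilyloxy)-6-methyl-5-methylidene-2-[(4,4,5,5-tetramethyl-1,3,2-dioxaborolan-2-yl)methyl]non-2-enoate; 13 3-methylbut-3-enal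
Product: 15 (4R,5R)-4-[(1R,3S)-1,6-bis(tert-butyldimethylsilyloxy)-3-methyl-2-methylidenehexyl]-3-methylidene-5-(2-methylprop-2-en-1-yl)oxolan-2-one, via borate ester 14 (not isolated)
Conditions: 13 (3 equiv), Sc(OTf)3 (10 mol%), PhMe, 0 °C→rt; then PPTS (cat.), 40 °C
Reagents that add atoms: none
Why: Lewis-acid-catalysed allylboration through a closed chair transition state and lactonisation of the borate onto the methyl ester, in which the (E)-alkene places C6 pseudo-axial and so gives the 7,8-syn adduct and the cis-lactone, while allylic 1,3-strain keeps H6 in the alkene plane so that the aldehyde attacks C7 anti to the bulky, σ-donating C5 branch and on the side of the silyloxy oxygen, which sets C7 and C8 relative to C6.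

Step 9
Reactants: 15 (4R,5R)-4-[(1R,3S)-1,6-bis(tert-butyldimethylsilyloxy)-3-methyl-2-methylidenehexyl]-3-methylidene-5-(2-methylprop-2-en-1-yl)oxolan-2-one
Product: 16 (4S,5R)-4-[(1R,3S)-1,6-dihydroxy-3-methyl-2-methylidenehexyl]-3-methylidene-5-(2-methylprop-2-en-1-yl)oxolan-2-one
Conditions: HF·pyridine, pyridine, THF, 0 °C→rt; crude diol taken on without delay
Reagents that add atoms: none
Why: Fluoride cleavage of both silyl ethers with pyridine-buffered HF is compatible with the α-methylene lactone and the alkenes and is too weakly acidic to equilibrate the lactone onto the freed C6 hydroxyl.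

Step 10
Reactants: 16 (4S,5R)-4-[(1R,3S)-1,6-dihydroxy-3-methyl-2-methylidenehexyl]-3-methylidene-5-(2-methylprop-2-en-1-yl)oxolan-2-one
Product: 17 (4R,5R)-4-[(1R,3S)-1,6-diacetoxy-3-methyl-2-methylidenehexyl]-3-methylidene-5-(2-methylprop-2-en-1-yl)oxolan-2-one (seco-diene diacetate)
Conditions: Ac2O, pyridine, DMAP (cat.), CH2Cl2, 0 °C
Reagents that add atoms: acetic anhydride, CC(=O)OC(C)=O
Why: DMAP-catalysed acylation esterifies the primary and the secondary allylic hydroxyl rapidly at 0 °C, faster than any acyl or lactone migration, and gives the diene for ring closure.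

Step 11
Reactants: 17 seco-diene diacetate
Product: 18 1,6-O,O-diacetylbritannilactone
Conditions: Stewart–Grubbs catalyst (N-o-tolyl NHC, Hoveyda-type Ru; 10 mol% in portions), 1,4-benzoquinone (20 mol%), PhMe (5 mM), 80 °C, Ar sparge
Reagents that add atoms: none
Why: Olefin metathesis by the Chauvin mechanism: the ruthenium carbene first exchanges onto the less hindered C10 methylidene, the resulting C10 alkylidene adds [2+2] across the C5 methylidene, and the ruthenacyclobutane cycloreverts to C5=C10 and Ru=CH2, with ethylene swept out to drive the reaction. The closest known reaction type is ring-closing metathesis of two 1,1-disubstituted olefins to tetrasubstituted cyclohexenes with second-generation NHC–Ru catalysts bearing small N-aryl groups at elevated temperature. The one ring closed is the six-membered carbocycle C5–C6–C7–C8–C9–C10, formed cis-fused to the lactone, whose cis C6 and C9 arms hold the two olefins within reach. No stereocentre is created, and C4, C6, C7 and C8 should stay untouched because the conditions are neutral and benzoquinone suppresses ruthenium hydride isomerisation. The selectivity needed is chemoselectivity against the C11=C13 methylene; it is secured by the acrylate-type electron poverty of that olefin and because its reaction with C5 or C10 could only give a cyclobutene or a bridgehead alkene of a 2-oxabicyclo[2.2.1]heptane, and the acetates are inert.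

Compound list
1 | (S)-citronellal, (3S)-3,7-dimethyloct-6-enal | O=CC[C@@H](C)CCC=C(C)C | starting material
2 | (3S)-3,7-dimethyl-2-methylideneoct-6-enal | O=CC(=C)[C@@H](C)CCC=C(C)C | intermediate
3 | methyl propiolate | C#CC(=O)OC | starting material
4 | methyl 3-(methylzincio)prop-2-ynoate (methylzinc alkynylide, not isolated) | C[Zn]C#CC(=O)OC | intermediate
5 | methyl (4S,6S)-4-hydroxy-6,10-dimethyl-5-methylideneundec-9-en-2-ynoate | COC(=O)C#C[C@@H](O)C(=C)[C@@H](C)CCC=C(C)C | intermediate
6 | ozonide (1,2,4-trioxolane) of the isopropylidene alkene of 5, mixture at the ring CH carbon, not isolated | COC(=O)C#C[C@@H](O)C(=C)[C@@H](C)CCC1OOC(C)(C)O1 | intermediate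
7 | methyl (4S,6S)-4-hydroxy-6-methyl-5-methylidene-9-oxonon-2-ynoate | COC(=O)C#C[C@@H](O)C(=C)[C@@H](C)CCC=O | intermediate
8 | chelated C11-alkenylaluminate with the C1 oxygen as alkoxyaluminate (drawn schematically, not isolated) | COC(=O)C1=C[C@H](C(=C)[C@@H](C)CCCO[AlH-](OCCOC)OCCOC)O[Al-]1(OCCOC)OCCOC.[Na+].[Na+] | intermediate
9 | methyl (2Z,4R,6S)-4,9-dihydroxy-2-iodo-6-methyl-5-methylidenenon-2-enoate | COC(=O)/C(I)=C/[C@@H](O)C(=C)[C@@H](C)CCCO | intermediate
10 | methyl (2Z,4R,6S)-4,9-bis(tert-butyldimethylsilyloxy)-2-iodo-6-methyl-5-methylidenenon-2-enoate | COC(=O)/C(I)=C/[C@@H](O[Si](C)(C)C(C)(C)C)C(=C)[C@@H](C)CCCO[Si](C)(C)C(C)(C)C | intermediate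
11 | methyl (2E,4R,6S)-4,9-bis(tert-butyldimethylsilyloxy)-6-methyl-5-methylidene-2-[(4,4,5,5-tetramethyl-1,3,2-dioxaborolan-2-yl)methyl]non-2-enoate | COC(=O)/C(CB1OC(C)(C)C(C)(C)O1)=C/[C@@H](O[Si](C)(C)C(C)(C)C)C(=C)[C@@H](C)CCCO[Si](C)(C)C(C)(C)C | intermediate
12 | 3-methylbut-3-en-1-ol | C=C(C)CCO | starting material
13 | 3-methylbut-3-enal | C=C(C)CC=O | intermediate
14 | open-chain 7,8-syn allylboration adduct, methyl ester with O8–Bpin borate (not isolated) | COC(=O)C(=C)[C@H]([C@@H](CC(C)=C)OB1OC(C)(C)C(C)(C)O1)[C@@H](O[Si](C)(C)C(C)(C)C)C(=C)[C@@H](C)CCCO[Si](C)(C)C(C)(C)C | intermediate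
15 | (4R,5R)-4-[(1R,3S)-1,6-bis(tert-butyldimethylsilyloxy)-3-methyl-2-methylidenehexyl]-3-methylidene-5-(2-methylprop-2-en-1-yl)oxolan-2-one (cis-lactone; 4S,6R,7R,8R in britannilactone numbering) | C=C1C(=O)O[C@H](CC(C)=C)[C@@H]1[C@@H](O[Si](C)(C)C(C)(C)C)C(=C)[C@@H](C)CCCO[Si](C)(C)C(C)(C)C | intermediate
16 | (4S,5R)-4-[(1R,3S)-1,6-dihydroxy-3-methyl-2-methylidenehexyl]-3-methylidene-5-(2-methylprop-2-en-1-yl)oxolan-2-one (seco-britannilactone) | C=C1C(=O)O[C@H](CC(C)=C)[C@@H]1[C@@H](O)C(=C)[C@@H](C)CCCO | intermediate
17 | (4R,5R)-4-[(1R,3S)-1,6-diacetoxy-3-methyl-2-methylidenehexyl]-3-methylidene-5-(2-methylprop-2-en-1-yl)oxolan-2-one (seco-diene diacetate, key-step precursor) | C=C1C(=O)O[C@H](CC(C)=C)[C@@H]1[C@@H](OC(C)=O)C(=C)[C@@H](C)CCCOC(C)=O | intermediate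
18 | 1,6-O,O-diacetylbritannilactone, (4S,6R,7R,8R) | C=C1C(=O)O[C@@H]2CC(C)=C([C@@H](C)CCCOC(C)=O)[C@H](OC(C)=O)[C@H]12 | target

Total step count: 11. Longest linear sequence: 10 steps (steps 1–6 and 8–11 from (S)-citronellal); step 7 is a one-step side branch.

Steps most likely to fail

Step 11. The ruthenium carbene may fail to engage the C5 methylidene, which sits between two branched carbons (C4 and the acetoxy-bearing C6), so that catalyst decay and olefin isomerisation outrun ring closure. The fallback sets out from diol 16 and closes the ring while C6 carries a free allylic hydroxyl (same catalyst class, PhMe, 60–80 °C). This removes the bulk and the chelating carbonyl of the acetate next to the reluctant olefin, and a free allylic hydroxyl is known to speed up metathesis at the adjacent alkene. The ring closure should give britannilactone F1, and diacetylation (Ac2O, pyridine, DMAP, CH2Cl2) returns to the route at 18.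

Step 8. The π-facial discrimination of the allylboration with respect to C6 may run opposite to plan, with attack anti to the silyloxy group instead of anti to the C5 branch, which would place C7 and C8 wrongly relative to C6. The fallback sets out from 2 and uses the mirror-image ProPhenol ligand in the alkynylation, which should give the (4R)-alkynol F2. The unchanged operations of steps 3–6, 8 and 9 then lead through its ozonide F3, the aldehyde F4, the alkenylaluminate F5, the iodo diol F6, the bis-silyl ether F7, the boronate F8, the borate ester F9, the lactone F10 and the diol F11. With the reversed facial preference this C6-epimeric series has C7 and C8 in the required absolute configuration. A double Mitsunobu esterification of F11 (AcOH, PPh3, DIAD, THF, 0 °C→rt) acetylates the C1 hydroxyl and inverts C6, and so returns to the route at 17.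

Step 6. Transmetalation of the α-boryl alkylzinc to the hindered α-palladated enoate may be slow, leading to protodeiodination or loss of alkene geometry. The fallback sets out from 10: Stille coupling with (tributylstannyl)methanol (Pd(PPh3)4, dioxane, 80 °C) should give the allylic alcohol F12, and acetylation (Ac2O, pyridine) the allylic acetate F13. Palladium-catalysed borylation with bis(pinacolato)diboron (Pd2(dba)3, DMSO, 50 °C) through the π-allyl complex then returns to the route at 11; the thermodynamically preferred geometry, with C6 trans to the ester, is the one required.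

Further compounds
F1 | step 11 | britannilactone (ring-closed 1,6-diol) | C=C1C(=O)O[C@@H]2CC(C)=C([C@@H](C)CCCO)[C@H](O)[C@H]12
F2 | step 8 | methyl (4R,6S)-4-hydroxy-6,10-dimethyl-5-methylideneundec-9-en-2-ynoate (C6 epimer of 5) | COC(=O)C#C[C@H](O)C(=C)[C@@H](C)CCC=C(C)C
F3 | step 8 | ozonide of F2 (C6 epimer of 6) | COC(=O)C#C[C@H](O)C(=C)[C@@H](C)CCC1OOC(C)(C)O1
F4 | step 8 | methyl (4R,6S)-4-hydroxy-6-methyl-5-methylidene-9-oxonon-2-ynoate (C6 epimer of 7) | COC(=O)C#C[C@H](O)C(=C)[C@@H](C)CCC=O
F5 | step 8 | chelated alkenylaluminate from F4 (C6 epimer of 8, drawn schematically) | COC(=O)C1=C[C@@H](C(=C)[C@@H](C)CCCO[AlH-](OCCOC)OCCOC)O[Al-]1(OCCOC)OCCOC.[Na+].[Na+]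
F6 | step 8 | methyl (2Z,4S,6S)-4,9-dihydroxy-2-iodo-6-methyl-5-methylidenenon-2-enoate (C6 epimer of 9) | COC(=O)/C(I)=C/[C@H](O)C(=C)[C@@H](C)CCCO
F7 | step 8 | methyl (2Z,4S,6S)-4,9-bis(tert-butyldimethylsilyloxy)-2-iodo-6-methyl-5-methylidenenon-2-enoate (C6 epimer of 10) | COC(=O)/C(I)=C/[C@H](O[Si](C)(C)C(C)(C)C)C(=C)[C@@H](C)CCCO[Si](C)(C)C(C)(C)C
F8 | step 8 | methyl (2E,4S,6S)-4,9-bis(tert-butyldimethylsilyloxy)-6-methyl-5-methylidene-2-[(4,4,5,5-tetramethyl-1,3,2-dioxaborolan-2-yl)methyl]non-2-enoate (C6 epimer of 11) | COC(=O)/C(CB1OC(C)(C)C(C)(C)O1)=C/[C@H](O[Si](C)(C)C(C)(C)C)C(=C)[C@@H](C)CCCO[Si](C)(C)C(C)(C)C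
F9 | step 8 | open-chain borate ester, C6 epimer of 14 | COC(=O)C(=C)[C@H]([C@@H](CC(C)=C)OB1OC(C)(C)C(C)(C)O1)[C@H](O[Si](C)(C)C(C)(C)C)C(=C)[C@@H](C)CCCO[Si](C)(C)C(C)(C)C
F10 | step 8 | cis-lactone bis-silyl ether, C6 epimer of 15 | C=C1C(=O)O[C@H](CC(C)=C)[C@@H]1[C@H](O[Si](C)(C)C(C)(C)C)C(=C)[C@@H](C)CCCO[Si](C)(C)C(C)(C)C
F11 | step 8 | cis-lactone diol, C6 epimer of 16 | C=C1C(=O)O[C@H](CC(C)=C)[C@@H]1[C@H](O)C(=C)[C@@H](C)CCCO
F12 | step 6 | methyl (2E,4R,6S)-4,9-bis(tert-butyldimethylsilyloxy)-2-(hydroxymethyl)-6-methyl-5-methylidenenon-2-enoate | COC(=O)/C(CO)=C/[C@@H](O[Si](C)(C)C(C)(C)C)C(=C)[C@@H](C)CCCO[Si](C)(C)C(C)(C)C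
F13 | step 6 | methyl (2E,4R,6S)-2-(acetoxymethyl)-4,9-bis(tert-butyldimethylsilyloxy)-6-methyl-5-methylidenenon-2-enoate | COC(=O)/C(COC(C)=O)=C/[C@@H](O[Si](C)(C)C(C)(C)C)C(=C)[C@@H](C)CCCO[Si](C)(C)C(C)(C)C
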